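**Strategy.** Ring A is never closed as a six-membered ring. A cyclopentanone that already holds the quaternary C4 (methyl C18, carboxyl C19; diterpene numbering, remark below) is enlarged by one carbon. In a β-oxido lithium carbenoid the C10–C4 bond shifts to the carbenoid carbon, which becomes C5. The C10(O)=C5 enolate so released adds to benzyl glyoxylate (C5–C6), and acid closes the C19–O–C6 lactone. The step exploits the 1,3-relation of the C10 oxygen and the C19 carboxyl across C5 in ring A. Methylenation and hydration then set C10. Decarboxylation at C6 gives a radical that joins a dienone made from (S)-perillic acid (C6–C7), and enolate alkylation closes ring D.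

Key step: step 3

Remark (numbering used throughout): ring A = C1, C2, C3, C4, C5, C10 (C4 bears methyl C18 and carboxyl C19; C10 bears methyl C20 and OH); lactone ring = C19, O, C6, C5, C4; C7 = linking CH2; ring C = C8, C9, C11, C12, C13, C14 (C9 ketone, C11=C12); ring D = C8, C15, C16, C13, C14 (C15 OAc, C16=C17). "Endo" at C15 means the face of the C9–C11–C12 bridge. C6 of compounds 7–11 is an epimer mixture; this centre becomes a radical in step 11.

Step 1
Reactants: 1 tert-butyl 2-oxocyclopentane-1-carboxylate
Product: 2 tert-butyl (1R)-1-methyl-2-oxocyclopentane-1-carboxylate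
Conditions: MeI, chiral N-spiro bis(binaphthyl) quaternary ammonium bromide (1 mol %, the enantiomer that gives the R ester), K2CO3, toluene, −20 °C
Reagents that add atoms: iodomethane, CI
Why: Asymmetric phase-transfer alkylation of a cyclic β-keto tert-butyl ester; the chiral ion pair shields one enolate face and sets the quaternary C4.

Step 2
Reactants: 2 tert-butyl (1R)-1-methyl-2-oxocyclopentane-1-carboxylate
Product: 3 tert-butyl (1R)-2-(dibromomethyl)-2-hydroxy-1-methylcyclopentane-1-carboxylate (both configurations at the carbinol carbon, the future C10)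
Conditions: CH2Br2, lithium 2,2,6,6-tetramethylpiperidide, THF, −78 °C; NH4Cl (aq)
Reagents that add atoms: dibromomethane, BrCBr
Why: Dibromomethyllithium, made in the presence of the ketone, undergoes 1,2-addition faster than enolisation; the new carbinol centre is erased in step 3.

Step 3
Reactants: 3 tert-butyl (1R)-2-(dibromomethyl)-2-hydroxy-1-methylcyclopentane-1-carboxylate, 4 benzyl glyoxylate
Product: 8 benzyl 7a-methyl-1,4-dioxo-octahydro-2-benzofuran-3-carboxylate (cis ring fusion, H-3a and the 7a-methyl on one face; C4 and C5 as in the target, C6 both epimers), via β-oxido lithium carbenoid 5 (not isolated), via ring-expanded lithium enolate 6 (not isolated), via lithium aldolate 7 (not isolated)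
Conditions: n-BuLi (2.2 equiv), THF, −95 → −78 °C; 4, −78 °C; then CF3CO2H, CH2Cl2, 0 °C
Reagents that add atoms: none
Why: Deprotonation and bromine–lithium exchange give carbenoid 5, in which the C10–C4 bond migrates to the carbenoid carbon C5 with loss of LiBr and retention at C4, so the five-membered ring becomes six-membered ring A as enolate 6; 6 adds to aldehyde 4 through C5, and acid removes isobutene and lactonises. The closest known reaction type is the β-oxido carbenoid one-carbon ring enlargement of cyclic ketones, with trapping of the regiodefined enolate by an aldehyde. Ring A is enlarged by a 1,2-shift, not closed; the lactone closes by 5-exo-trig attack of the C6 hydroxyl on the C19 carboxyl. C5 is controlled by the quaternary C4: only the isomer with C6 cis to C19 gives the cis-fused lactone, and the C5 epimer can equilibrate through the C10 enol under the acid; C6 is not controlled. The step needs migration of C4 and not of C1; the fully substituted C4 should migrate in preference to the methylene, as the more substituted carbon normally does in this rearrangement, although its ester group narrows the margin.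

Step 4
Reactants: 8 benzyl 7a-methyl-1,4-dioxo-octahydro-2-benzofuran-3-carboxylate
Product: 9 benzyl 7a-methyl-4-methylidene-1-oxo-octahydro-2-benzofuran-3-carboxylate
Conditions: Zn, CH2Br2, TiCl4, THF–CH2Cl2, 0 °C → rt
Reagents that add atoms: dibromomethane, BrCBr
Why: Non-basic gem-dizinc/titanium carbonyl methylenation takes the C10 ketone only, spares lactone and ester, and avoids β-elimination of the β-acyloxy ketone; C5 is no longer epimerisable afterwards.

Step 5
Reactants: 9 benzyl 7a-methyl-4-methylidene-1-oxo-octahydro-2-benzofuran-3-carboxylate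
Product: 10 benzyl 4-hydroxy-4,7a-dimethyl-1-oxo-octahydro-2-benzofuran-3-carboxylate (10-OH, H5 and C18 on one face)
Conditions: Co(acac)2 (20 mol %), PhSiH3, O2 (1 atm), THF, rt
Reagents that add atoms: dioxygen, O=O
Why: Mukaiyama hydration: hydrogen-atom transfer to the CH2 terminus gives the tertiary C10 radical, which should take up O2 on the convex face away from the lactone (anti to the axial C19), placing OH cis to H5 and C20 cis to C19.

Step 6
Reactants: 10 benzyl 4-hydroxy-4,7a-dimethyl-1-oxo-octahydro-2-benzofuran-3-carboxylate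
Product: 11 4-hydroxy-4,7a-dimethyl-1-oxo-octahydro-2-benzofuran-3-carboxylic acid
Conditions: H2 (1 atm), Pd/C (10 % palladium on carbon), EtOAc, rt
Reagents that add atoms: none
Why: Neutral hydrogenolysis of the benzyl ester leaves the lactone and tertiary alcohol untouched.

Step 7
Reactants: 12 (S)-perillic acid
Product: 13 (4S)-1-(methylsulfanyl)-4-(prop-1-en-2-yl)cyclohex-2-ene-1-carboxylic acid (both configurations at C1)
Conditions: LDA (2.2 equiv), THF, −78 → 0 °C; MeSSMe, −78 °C; 1 M HCl
Reagents that add atoms: dimethyl disulfide, CSSC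
Why: γ-Deprotonation gives the dienediolate, which is sulfenylated at the α-carbon with shift of the alkene to C11=C12; the C13 stereocentre is not touched.

Step 8
Reactants: 13 (4S)-1-(methylsulfanyl)-4-(prop-1-en-2-yl)cyclohex-2-ene-1-carboxylic acid
Product: 14 (4S)-4-(prop-1-en-2-yl)cyclohex-2-en-1-one
Conditions: N-chlorosuccinimide (1.05 equiv), NaHCO3, MeCN–H2O, 0 °C → rt
Reagents that add atoms: water, O
Why: Oxidative decarboxylation of an α-alkylthio acid: S-chlorination, loss of CO2 to the allyl thionium ion and hydrolysis give the enone with C13 unchanged.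

Step 9
Reactants: 14 (4S)-4-(prop-1-en-2-yl)cyclohex-2-en-1-one
Product: 15 (4S)-6-[(dimethylamino)methyl]-4-(prop-1-en-2-yl)cyclohex-2-en-1-one (both configurations at C6, the future C8)
Conditions: LDA, THF, −78 °C; CH2=NMe2 I, −78 °C → rt
Reagents that add atoms: N,N-dimethylmethyleneiminium iodide (Eschenmoser's salt), C=[N+](C)C.[I-]
Why: Kinetic deprotonation of the enone gives the cross-conjugated α′-enolate, which undergoes a Mannich reaction at the future C8.

Step 10
Reactants: 15 (4S)-6-[(dimethylamino)methyl]-4-(prop-1-en-2-yl)cyclohex-2-en-1-one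
Product: 17 (4S)-6-methylidene-4-(prop-1-en-2-yl)cyclohex-2-en-1-one (used at once), via trimethylammonium iodide 16 (not isolated)
Conditions: MeI, CH2Cl2, rt; then NaHCO3 (aq), CH2Cl2, 0 °C
Reagents that add atoms: none
Why: Quaternisation and mild E1cb elimination of the β-ammonio ketone give the α-methylene ketone; the weak base avoids isomerisation of the dienone to the phenol.

Step 11
Reactants: 11 4-hydroxy-4,7a-dimethyl-1-oxo-octahydro-2-benzofuran-3-carboxylic acid, 17 (4S)-6-methylidene-4-(prop-1-en-2-yl)cyclohex-2-en-1-one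
Product: 18 4-hydroxy-4,7a-dimethyl-3-{[(5S)-2-oxo-5-(prop-1-en-2-yl)cyclohex-3-en-1-yl]methyl}hexahydro-2-benzofuran-1(3H)-one (C7 on the face of H5; both configurations at C8)
Conditions: [Ir(dF(CF3)ppy)2(dtbbpy)]PF6 (1 mol %), K2HPO4, 17 (1.5 equiv), DMF, blue LEDs, rt
Reagents that add atoms: none
Why: Photoredox decarboxylative Giese reaction: the α-acyloxy radical at C6 adds to the terminal carbon of the exocyclic enone from the convex lactone face, anti to C10, setting C6; the α-keto radical is reduced and protonated, and the C8 centre is re-made in step 13.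

Step 12
Reactants: 18 seco-ketone with isopropenyl group
Product: 19 4-hydroxy-4,7a-dimethyl-3-{[(5S)-5-(3-chloroprop-1-en-2-yl)-2-oxocyclohex-3-en-1-yl]methyl}hexahydro-2-benzofuran-1(3H)-one
Conditions: Ca(OCl)2, CO2 (dry ice), CH2Cl2–H2O, 0 °C
Reagents that add atoms: calcium hypochlorite, [Ca+2].[O-]Cl.[O-]Cl
Why: Ene-type allylic chlorination by HOCl converts the electron-rich isopropenyl group into the 2-(chloromethyl)allyl group (C15–Cl), while the electron-poor enone is inert.

Step 13
Reactants: 19 allylic chloride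
Product: 20 4-hydroxy-4,7a-dimethyl-3-{[6-methylidene-2-oxobicyclo[3.2.1]oct-3-en-1-yl]methyl}hexahydro-2-benzofuran-1(3H)-one (C8 and C13 as in the target)
Conditions: KHMDS (2.2 equiv), THF, −78 → 0 °C
Reagents that add atoms: none
Why: The kinetic α′-enolate at C8 alkylates intramolecularly (5-exo-tet; SN2 and SN2′ give the same product) to close ring D; only the 1,3-cis bridge can form, so C13 dictates the quaternary C8.

Step 14
Reactants: 20 bicyclo[3.2.1]octenone
Product: 21 7-hydroxy derivative of 20 (15-OH, both epimers, exo expected to dominate)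
Conditions: SeO2 (cat.), t-BuOOH, CH2Cl2, rt
Reagents that add atoms: tert-butyl hydroperoxide, CC(C)(C)OO
Why: Allylic oxidation by ene reaction and [2,3]-shift at C15, the only non-bridgehead allylic position of the C16=C17 alkene; the C15 configuration is irrelevant here.

Step 15
Reactants: 21 allylic alcohol
Product: 22 4-hydroxy-4,7a-dimethyl-3-{[6-methylidene-2,7-dioxobicyclo[3.2.1]oct-3-en-1-yl]methyl}hexahydro-2-benzofuran-1(3H)-one
Conditions: Dess–Martin periodinane, NaHCO3, CH2Cl2, 0 °C
Reagents that add atoms: none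
Why: Mild oxidation of the secondary allylic alcohol; the tertiary C10 alcohol cannot be oxidised.

Step 16
Reactants: 22 enedione
Product: 23 7-endo-hydroxy derivative (15-OH on the face of the C9 bridge, as in the target)
Conditions: NaBH4 (1.0 equiv), CeCl3·7H2O, MeOH, −78 °C
Reagents that add atoms: none
Why: Luche reduction: hydride should attack the strained, cross-conjugated C15 ketone from the open exo face (side of C14), giving the endo alcohol, in preference to the better-conjugated C9 enone carbonyl.

Step 17
Reactants: 23 endo allylic alcohol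
Product: 24 target (CNP0172716.1)
Conditions: Ac2O, pyridine, DMAP (cat.), CH2Cl2, 0 °C
Reagents that add atoms: acetic anhydride, CC(=O)OC(C)=O
Why: Acylation of the secondary C15 alcohol; the hindered tertiary C10 alcohol does not react under these conditions.

**Compound list**

1 | tert-butyl 2-oxocyclopentane-1-carboxylate | CC(C)(C)OC(=O)C1CCCC1=O | starting material
2 | tert-butyl (1R)-1-methyl-2-oxocyclopentane-1-carboxylate | CC(C)(C)OC(=O)[C@]1(C)CCCC1=O | intermediate
3 | tert-butyl (1R)-2-(dibromomethyl)-2-hydroxy-1-methylcyclopentane-1-carboxylate (carbinol epimers) | CC(C)(C)OC(=O)[C@]1(C)CCCC1(O)C(Br)Br | intermediate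
4 | benzyl glyoxylate (benzyl 2-oxoacetate) | O=CC(=O)OCc1ccccc1 | starting material
5 | β-oxido lithium carbenoid (O-lithio, C-lithio-bromo form of 3) | CC(C)(C)OC(=O)[C@]1(C)CCCC1(O[Li])C([Li])Br | intermediate
6 | ring-expanded lithium enolate, tert-butyl (1R)-3-(lithiooxy)-1-methylcyclohex-2-ene-1-carboxylate | CC(C)(C)OC(=O)[C@]1(C)CCCC(O[Li])=C1 | intermediate
7 | lithium aldolate, tert-butyl 2-[2-(benzyloxy)-1-(lithiooxy)-2-oxoethyl]-1-methyl-3-oxocyclohexane-1-carboxylate (side chain cis to the ester; C6 epimers) | CC(C)(C)OC(=O)[C@]1(C)CCCC(=O)[C@@H]1C(O[Li])C(=O)OCc1ccccc1 | intermediate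
8 | benzyl 7a-methyl-1,4-dioxo-octahydro-2-benzofuran-3-carboxylate (cis-fused; C6 epimers) | O=C(OCc1ccccc1)C1OC(=O)[C@]2(C)CCCC(=O)[C@H]12 | intermediate
9 | benzyl 7a-methyl-4-methylidene-1-oxo-octahydro-2-benzofuran-3-carboxylate | O=C(OCc1ccccc1)C1OC(=O)[C@]2(C)CCCC(=C)[C@H]12 | intermediate
10 | benzyl 4-hydroxy-4,7a-dimethyl-1-oxo-octahydro-2-benzofuran-3-carboxylate (OH, H-3a, 7a-methyl on one face) | O=C(OCc1ccccc1)C1OC(=O)[C@]2(C)CCC[C@@](C)(O)[C@H]12 | intermediate
11 | 4-hydroxy-4,7a-dimethyl-1-oxo-octahydro-2-benzofuran-3-carboxylic acid | OC(=O)C1OC(=O)[C@]2(C)CCC[C@@](C)(O)[C@H]12 | intermediate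
12 | (S)-perillic acid, (4S)-4-(prop-1-en-2-yl)cyclohex-1-ene-1-carboxylic acid | C=C(C)[C@H]1CCC(C(=O)O)=CC1 | starting material
13 | (4S)-1-(methylsulfanyl)-4-(prop-1-en-2-yl)cyclohex-2-ene-1-carboxylic acid (C1 epimers) | C=C(C)[C@@H]1C=CC(SC)(C(=O)O)CC1 | intermediate
14 | (4S)-4-(prop-1-en-2-yl)cyclohex-2-en-1-one | C=C(C)[C@@H]1C=CC(=O)CC1 | intermediate
15 | (4S)-6-[(dimethylamino)methyl]-4-(prop-1-en-2-yl)cyclohex-2-en-1-one (C6 epimers) | C=C(C)[C@@H]1C=CC(=O)C(CN(C)C)C1 | intermediate
16 | trimethyl{[(5S)-2-oxo-5-(prop-1-en-2-yl)cyclohex-3-en-1-yl]methyl}ammonium iodide | C=C(C)[C@@H]1C=CC(=O)C(C[N+](C)(C)C)C1.[I-] | intermediate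
17 | (4S)-6-methylidene-4-(prop-1-en-2-yl)cyclohex-2-en-1-one | C=C(C)[C@@H]1C=CC(=O)C(=C)C1 | intermediate
18 | Giese adduct, lactone joined through C6–C7 to C8 of the ring C enone (C8 epimers) | C=C(C)[C@@H]1C=CC(=O)C(C[C@H]2OC(=O)[C@]3(C)CCC[C@@](C)(O)[C@H]23)C1 | intermediate
19 | allylic chloride of 18 (3-chloroprop-1-en-2-yl on C13) | C=C(CCl)[C@@H]1C=CC(=O)C(C[C@H]2OC(=O)[C@]3(C)CCC[C@@](C)(O)[C@H]23)C1 | intermediate
20 | 15-deoxy-15-deacetoxy bicyclo[3.2.1]octenone (ring D closed, C15 = CH2) | C=C1[C@@H]2C=CC(=O)[C@@](C[C@H]3OC(=O)[C@]4(C)CCC[C@@](C)(O)[C@H]34)(C2)C1 | intermediate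
21 | 15-hydroxy compound (C15 epimers) | C=C1[C@@H]2C=CC(=O)[C@@](C[C@H]3OC(=O)[C@]4(C)CCC[C@@](C)(O)[C@H]34)(C2)C1O | intermediate
22 | 9,15-dione (C15 ketone, C16=C17) | C=C1[C@@H]2C=CC(=O)[C@@](C[C@H]3OC(=O)[C@]4(C)CCC[C@@](C)(O)[C@H]34)(C2)C1=O | intermediate
23 | 15-endo alcohol (deacetyl target) | C=C1[C@@H]2C=CC(=O)[C@@](C[C@H]3OC(=O)[C@]4(C)CCC[C@@](C)(O)[C@H]34)(C2)[C@@H]1O | intermediate
24 | CNP0172716.1 | C=C1[C@@H]2C=CC(=O)[C@@](C[C@H]3OC(=O)[C@]4(C)CCC[C@@](C)(O)[C@H]34)(C2)[C@@H]1OC(C)=O | target

**Step count.** 17 steps in total; longest linear sequence 13 steps (steps 1–6 and 11–17).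

**Steps most likely to fail**

Step 3. The 1,2-shift may take the methylene carbon C1 in place of the ester-bearing C4, or the hindered β-alkoxide ester may fragment by retro-aldol cleavage. The fallback sets out from 3 and removes the electron-withdrawing group from the migrating carbon. i-Bu2AlH (CH2Cl2, −78 → 0 °C) reduces the tert-butyl ester to [2-(dibromomethyl)-2-hydroxy-1-methylcyclopentyl]methanol F1. TBSCl and imidazole silylate the primary hydroxyl to give the silyl ether F2. n-BuLi (2.2 equiv, −95 °C), then 4 and an NH4Cl quench, give the ring-expanded aldol adduct F3, now by migration of a purely alkyl quaternary carbon. HF·pyridine frees the hydroxymethyl group to give the keto diol F4. TEMPO (cat.) with PhI(OAc)2 oxidises the primary alcohol through the lactol to the lactone, which is compound 8.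

Step 11. Single-electron oxidation of the α-acyloxy carboxylate may be sluggish, and dienone 17 may be lost by dimerisation or by isomerisation to the phenol before it is trapped. The fallback sets out from 11. N-Hydroxyphthalimide, N,N′-diisopropylcarbodiimide and DMAP (cat.) give the N-acyloxyphthalimide F5. The C6 radical is then formed reductively (Ru(bpy)3(PF6)2, Hantzsch ester, i-Pr2NEt, CH2Cl2, blue LEDs) in the presence of the isolated ammonium iodide 16, from which the amine base releases 17 slowly in the flask. The adduct is compound 18.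

Step 16. The C9 enone carbonyl may be reduced in competition, or hydride may be delivered from the concave face. The fallback sets out from 22. Excess NaBH4 with CeCl3·7H2O (MeOH, 0 °C) reduces both carbonyls to the 9,15-diol F6. MnO2 (CH2Cl2, rt) then re-oxidises only the ring C allylic alcohol, because the endo C15 hydroxyl sits in the concave pocket next to the quaternary C8. This returns compound 23.

**Further compounds**

F1 | step 3 | [2-(dibromomethyl)-2-hydroxy-1-methylcyclopentyl]methanol (C4 as in 3) | OC[C@]1(C)CCCC1(O)C(Br)Br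
F2 | step 3 | 2-{[tert-butyl(dimethyl)silyl]oxymethyl}-1-(dibromomethyl)-2-methylcyclopentan-1-ol | CC(C)(C)[Si](C)(C)OC[C@]1(C)CCCC1(O)C(Br)Br
F3 | step 3 | benzyl 2-{2-[(tert-butyldimethylsilyl)oxymethyl]-2-methyl-6-oxocyclohexyl}-2-hydroxyacetate | CC(C)(C)[Si](C)(C)OC[C@]1(C)CCCC(=O)[C@@H]1C(O)C(=O)OCc1ccccc1
F4 | step 3 | benzyl 2-hydroxy-2-[2-(hydroxymethyl)-2-methyl-6-oxocyclohexyl]acetate | OC[C@]1(C)CCCC(=O)[C@@H]1C(O)C(=O)OCc1ccccc1
F5 | step 11 | 1,3-dioxoisoindolin-2-yl 4-hydroxy-4,7a-dimethyl-1-oxo-octahydro-2-benzofuran-3-carboxylate | O=C(ON1C(=O)c2ccccc2C1=O)C1OC(=O)[C@]2(C)CCC[C@@](C)(O)[C@H]12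
F6 | step 16 | 9,15-diol of 22 (15-OH endo, C9 carbinol either epimer) | C=C1[C@@H]2C=CC(O)[C@@](C[C@H]3OC(=O)[C@]4(C)CCC[C@@](C)(O)[C@H]34)(C2)[C@@H]1O
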